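(The data were computed from invented constants.)

Late in this flask Z thins ever more slowly, so count its stretching half-life. Z (substrate) takes up D (reagent) to give G (mono adduct), then J (bis adduct), with L (other product) beside them.

| flask | Z | D | remark | time |
|---|---|---|---|---|
| noon | 0.10 M | 0.20 M | the very flask that is asked about, followed so far |  |
| flask | 0.10 M | 0.200 M |  | 25 min |

noon run (percent of the Z charged)

| time / min | G / % | L / % | Z / % | J / % |
|---|---|---|---|---|
| 0.417 | 2 | 0 | 98 | 0 |
| 1.33 | 9 | 0 | 90 | 3 |
| 2.50 | 6 | 1 | 81 | 9 |
| 4.00 | 14 | 3 | 74 | 16 |
| 5.00 | 11 | 4 | 70 | 20 |

(standard deviation of a reading: 2 percentage points)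

* the species that holds most of what was charged as Z, at 25 min (G / J / Z / L)
* the largest share itself, whichever of these holds it, in percent of the Z charged

- what was read earlier has a scatter of 2 percentage points, one standard deviation

In the noon run G stays roughly flat while J climbs, so each Z lost costs close to two D. D was charged at two per Z, so D stays near twice Z and the loss of Z is second order. The fraction of Z left is then the inverse of one plus t/τ. The reading of 70% at 5.00 min gives τ = 11.7 min, the time for Z to fall to half of its charge.

By my reckoning the curve starts down at 0.0855 min⁻¹ of the charge, with a long bend and no sharp knee. Each further halving takes twice as long as the one before. With G held at its reading of 11%, J + L crosses Z near 14.6 min. Z is still falling at 25 min, where this reckoning puts it at 31.8%. That leaves J + L at 57.2%, and splitting this as the last readings of J and L do gives J 47.7%, more than Z.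

The forecast also says J, but at 42%, within 31% to 51%, with L near 20% by a leak from G: “I take the G route”.

This flask gives J at 60.6%, with Z at 30.5% and L at 3.15%.

    Z + D → G (k = 0.420 M⁻¹ min⁻¹)
    D + G → J (k = 2.50 M⁻¹ min⁻¹)
    D + G → L (k = 0.130 M⁻¹ min⁻¹)

J stands there partly because D falls and partly because the run ends: with D held it reaches 81.2%, and in a run ten times as long 90.3%. For that long run τ gives Z 4.47%, and the flask holds 4.17%. In the neighbour flask with 0.50 M of D, an excess of 0.300 M stays beyond two per Z, so by the same τ the ratio Z/D decays exponentially with time constant 7.78 min. That predicts Z 2.45%, and that neighbour flask holds 2.53%.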